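**Plan**

1. Quinone locants used below: C-1 (C=O next to the C-methyl), C-2 (methyl), C-3 (henicosyl), C-4 (C=O), C-5 (OMe), C-6 (H). The retrosynthesis first removes the O-methyl group (hydroxyquinone 11) and the C-4 oxygen (resorcinol 10), then puts an ester back on C-2 (9). Last, it cuts the ring at C-1/C-6 and C-2/C-3 in one operation into dimethyl methylmalonate (C-1, C-2 and the methyl) and pentacos-3-yn-2-one (C-3 to C-6 with the chain).
2. Enabling feature: the oxygens on C-1 and C-5 are 1,3-related across C-6–H, and C-3 is β to the C-5 oxygen. The ring is thus a folded polyketide: C-3 is the fatty acyl carbon, C-2/C-1 a methylmalonate unit, C-6/C-5 an acetate unit. A methylmalonate anion can therefore add to C-3 of an ynone, and its ester carbon C-1 can then acylate the acetyl methyl C-6, as in the presumed biosynthesis.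
3. Forward: the C21 chain is in place before the ring (docosan-1-ol, aldehyde, terminal alkyne, ynone). The only ring is made in step 4, already at the resorcinol oxidation level because an alkyne is used.
4. The extra ester (the activating helper on C-2) leaves in step 5 with aromatization. C-4 is then oxidized (the C-2 methyl blocks the other para position), and O-methylation ends the route.
5. Stereochemistry: the target has no stereogenic element. The quaternary carbon of 9 is racemic and is erased in step 5.

Key step: step 4

Remark: 9 is drawn as the diketo tautomer; it should exist mainly as its enol forms, which does not change the later steps.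

**Step 1**
Reactants: 1 docosan-1-ol
Product: 2 docosanal
Conditions: PhI(OAc)2, TEMPO (cat.), CH2Cl2, 30 °C
Reagents that add atoms: none
Why: The oxoammonium-mediated (TEMPO/PhI(OAc)2) oxidation of a primary alcohol should stop at the aldehyde, because no water is present to hydrate it for further oxidation.

**Step 2**
Reactants: 2 docosanal
Product: 3 tricos-1-yne
Conditions: K2CO3, MeOH/THF, 0 °C → rt
Reagents that add atoms: dimethyl (1-diazo-2-oxopropyl)phosphonate, CC(=O)C(=[N+]=[N-])P(=O)(OC)OC
Why: In the Ohira–Bestmann form of the Seyferth–Gilbert homologation, methanolysis of the reagent gives the diazomethylphosphonate anion, whose Horner–Wadsworth–Emmons-type addition to the aldehyde, loss of N2 and 1,2-hydrogen shift should give the terminal alkyne under conditions mild enough for an enolizable aldehyde.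

**Step 3**
Reactants: 3 tricos-1-yne; 4 N-methoxy-N-methylacetamide
Product: 6 pentacos-3-yn-2-one, via lithium tricos-1-yn-1-ide 5 (not isolated)
Conditions: n-BuLi, THF, −20 → 0 °C; then 4, −20 °C → rt; 1 M HCl
Reagents that add atoms: none
Why: In this Weinreb ketone synthesis the chelated tetrahedral adduct of the lithium acetylide should survive until the acidic quench, so the ynone is never exposed to acetylide.

**Step 4**
Reactants: 6 pentacos-3-yn-2-one; 7 dimethyl 2-methylpropanedioate
Product: 9 methyl 2-henicosyl-1-methyl-4,6-dioxocyclohex-2-ene-1-carboxylate, via Michael adduct 8 (not isolated)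
Conditions: NaOMe (2.2 equiv), MeOH/THF, 0 → 65 °C; then 1 M HCl
Reagents that add atoms: none
Why: Methoxide forms the tertiary anion of 7, which adds in conjugate fashion to the alkyne carbon β to the carbonyl of 6 (new bond between the methyl-bearing and the henicosyl-bearing carbon) to give enone 8; the methyl ketone enolate of its Z isomer then attacks one ester group (new bond between the acetyl methyl carbon and the ester carbonyl carbon), methoxide leaves, and the product is drained off as its stabilized β-diketone enolate. The closest known reaction type is the Michael–Claisen annulation of malonates with α,β-unsaturated methyl ketones that gives cyclohexane-1,3-diones; the ynone only raises the oxidation level by one double bond. The ring closes in a 6-(enolendo)-exo-trig Claisen condensation. The single new stereocenter, the quaternary ring carbon, forms as a racemate and needs no control because step 5 erases it. The step needs 1,4- instead of 1,2-addition (stabilized soft anion, reversible 1,2-addition), the Z enone geometry (the E and Z forms of 8 should interconvert under methoxide through the γ-dienolate or by addition–elimination of methoxide, and only Z is removed by cyclization) and C- instead of O-acylation (an enol lactone would be reopened by methoxide, and the methyl group on the malonate carbon rules out an aromatic pyrone as well as a second Michael addition).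

**Step 5**
Reactants: 9 methyl 2-henicosyl-1-methyl-4,6-dioxocyclohex-2-ene-1-carboxylate
Product: 10 5-henicosyl-4-methylbenzene-1,3-diol
Conditions: LiCl, DMSO/H2O, 150 °C
Reagents that add atoms: none
Why: In this Krapcho dealkoxycarbonylation chloride should remove the ester methyl by SN2 attack, the β-keto carboxylate loses CO2, and the dienol formed is the keto tautomer of the resorcinol, so aromatization makes the step irreversible and erases the stereocenter.

**Step 6**
Reactants: 10 5-henicosyl-4-methylbenzene-1,3-diol
Product: 11 3-henicosyl-5-hydroxy-2-methylcyclohexa-2,5-diene-1,4-dione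
Conditions: (KSO3)2NO (Fremy's salt), KH2PO4, H2O/THF, 0 °C → rt
Reagents that add atoms: potassium nitrosodisulfonate (KSO3)2NO, [K+].[K+].[O-]S(=O)(=O)N([O])S(=O)(=O)[O-]
Why: In this Teuber oxidation the nitroxyl radical abstracts a phenolic hydrogen and a second equivalent should couple at C-6 of 10 (para to the C-3 hydroxyl, ortho to the C-1 hydroxyl), because the position para to the C-1 hydroxyl carries the methyl group and the carbon between the hydroxyls is not the site attacked in 5-alkylresorcinols; collapse gives the 2-hydroxy-1,4-benzoquinone.

**Step 7**
Reactants: 11 3-henicosyl-5-hydroxy-2-methylcyclohexa-2,5-diene-1,4-dione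
Product: 12 3-henicosyl-5-methoxy-2-methylcyclohexa-2,5-diene-1,4-dione
Conditions: MeOH/CH2Cl2, H2SO4 (cat.), 40 °C
Reagents that add atoms: methanol, CO
Why: The hydroxyquinone is a vinylogous carboxylic acid, so acid-catalysed addition–elimination of methanol at the hydroxyl-bearing carbon (a Fischer-type etherification, as with 2-hydroxy-1,4-naphthoquinone) should give the methyl ether of the only hydroxyl, and the para-quinone is the only stable arrangement of the three oxygens.

**Compound list**

1 | docosan-1-ol | CCCCCCCCCCCCCCCCCCCCCCO | starting material
2 | docosanal | CCCCCCCCCCCCCCCCCCCCCC=O | intermediate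
3 | tricos-1-yne | CCCCCCCCCCCCCCCCCCCCCC#C | intermediate
4 | N-methoxy-N-methylacetamide | CC(=O)N(C)OC | starting material
5 | lithium tricos-1-yn-1-ide (not isolated) | CCCCCCCCCCCCCCCCCCCCCC#C[Li] | intermediate
6 | pentacos-3-yn-2-one | CCCCCCCCCCCCCCCCCCCCCC#CC(C)=O | intermediate
7 | dimethyl 2-methylpropanedioate (dimethyl methylmalonate) | COC(=O)C(C)C(=O)OC | starting material
8 | dimethyl 2-methyl-2-[(3Z)-2-oxopentacos-3-en-4-yl]propanedioate (not isolated; the Z isomer is the one that cyclizes and is in equilibrium with the E isomer) | CCCCCCCCCCCCCCCCCCCCCC(=C/C(C)=O)/C(C)(C(=O)OC)C(=O)OC | intermediate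
9 | methyl 2-henicosyl-1-methyl-4,6-dioxocyclohex-2-ene-1-carboxylate (racemic) | CCCCCCCCCCCCCCCCCCCCCC1=CC(=O)CC(=O)C1(C)C(=O)OC | intermediate
10 | 5-henicosyl-4-methylbenzene-1,3-diol | CCCCCCCCCCCCCCCCCCCCCc1cc(O)cc(O)c1C | intermediate
11 | 3-henicosyl-5-hydroxy-2-methylcyclohexa-2,5-diene-1,4-dione | CCCCCCCCCCCCCCCCCCCCCC1=C(C)C(=O)C=C(O)C1=O | intermediate
12 | 3-henicosyl-5-methoxy-2-methylcyclohexa-2,5-diene-1,4-dione | CCCCCCCCCCCCCCCCCCCCCC1=C(C)C(=O)C=C(OC)C1=O | target

**Summary**

Total step count: 7.
Longest linear sequence: 7 steps (1 to 12); 4 and 7 are purchased.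

**Steps most likely to fail**

Step 4. The ynone may isomerize under base to allenyl and dienyl ketones that oligomerize, the open-chain adduct may stall because its enone geometry does not equilibrate, or closure may occur through oxygen. The fallback sets out from 2 and comes back at 10.
- Wittig olefination of 2 with 1-(triphenylphosphoranylidene)propan-2-one (toluene, 80 °C) should give (3E)-pentacos-3-en-2-one F1.
- The classical Michael–Claisen annulation of this enone with 7 (NaOMe, MeOH, reflux) should give methyl 2-henicosyl-1-methyl-4,6-dioxocyclohexane-1-carboxylate F2.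
- Saponification and acid-induced decarboxylation (aq. NaOH, then HCl, heat) should give 5-henicosyl-4-methylcyclohexane-1,3-dione F3.
- Bromination–dehydrobromination (Br2, DMF, 0 °C, then 140 °C) should aromatize F3 to 10.

Step 6. The oxidant may attack the carbon between the two hydroxyls, the hydroxyquinone may be oxidized further or couple oxidatively, or the waxy substrate may transfer poorly to the aqueous oxidant. The fallback sets out from 9 and comes back at 12; it puts the methyl ether on before the oxidation and uses the ester of 9 as a regiocontrol element.
- Acid-catalysed enol etherification of 9 (HC(OMe)3, TsOH cat., MeOH, rt) should take place at the carbonyl remote from the quaternary carbon and give methyl 2-henicosyl-4-methoxy-1-methyl-6-oxocyclohexa-2,4-diene-1-carboxylate F4.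
- NaOMe in MeOH/THF should remove the ester as dimethyl carbonate in an aromatization-driven retro-Claisen cleavage and give 3-henicosyl-5-methoxy-2-methylphenol F5. Exchange of methoxide at the enol ether carbon is degenerate and does no harm.
- Oxidation of this monophenol at its free para position (O2, Co(salen), DMF) should give 12.

Step 7. The etherification equilibrium may stay incomplete, or the hydroxyquinone may decompose under acid by addition of methanol to the ring or by self-condensation. The fallback sets out from 11 and comes back at 12.
- Reduction with Na2S2O4 (THF/H2O) should give 6-henicosyl-5-methylbenzene-1,2,4-triol F6, which is methylated at once.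
- Exhaustive methylation (Me2SO4, K2CO3, acetone, reflux) should give 3-henicosyl-1,2,5-trimethoxy-4-methylbenzene F7.
- Oxidative demethylation of the para-dimethoxy pair ((NH4)2Ce(NO3)6, MeCN/H2O, 0 °C) should give 12.

**Further compounds**

F1 | step 4 | (3E)-pentacos-3-en-2-one | CCCCCCCCCCCCCCCCCCCCC/C=C/C(C)=O
F2 | step 4 | methyl 2-henicosyl-1-methyl-4,6-dioxocyclohexane-1-carboxylate (racemic mixture of diastereomers) | CCCCCCCCCCCCCCCCCCCCCC1CC(=O)CC(=O)C1(C)C(=O)OC
F3 | step 4 | 5-henicosyl-4-methylcyclohexane-1,3-dione (racemic mixture of diastereomers) | CCCCCCCCCCCCCCCCCCCCCC1CC(=O)CC(=O)C1C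
F4 | step 6 | methyl 2-henicosyl-4-methoxy-1-methyl-6-oxocyclohexa-2,4-diene-1-carboxylate (racemic) | CCCCCCCCCCCCCCCCCCCCCC1=CC(OC)=CC(=O)C1(C)C(=O)OC
F5 | step 6 | 3-henicosyl-5-methoxy-2-methylphenol | CCCCCCCCCCCCCCCCCCCCCc1cc(OC)cc(O)c1C
F6 | step 7 | 6-henicosyl-5-methylbenzene-1,2,4-triol | CCCCCCCCCCCCCCCCCCCCCc1c(C)c(O)cc(O)c1O
F7 | step 7 | 3-henicosyl-1,2,5-trimethoxy-4-methylbenzene | CCCCCCCCCCCCCCCCCCCCCc1c(C)c(OC)cc(OC)c1OC
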